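**Retrosynthetic overview**

1. Germacrane numbering is used: ring C1–C10 (C4–C5 oxirane, C6 ester carbinol, C7 ring fusion, C8 lactone carbinol, C9 free carbinol, C10 CH–CH3), lactone carbons C11–C13. The enabling feature is the O–C8–C9(OH)–C10 array of the ten-membered ring: a vicinal dioxygen pattern whose carbinol C9 is bonded to the methine C10, which is what a C8–C9 oxirane carbenoid leaves after insertion into a C10–B bond and oxidation.
2. Key disconnection: ten-membered carbocycle ⇐ eleven-membered cyclic boronate complex (boron between C9 and C10) ⇐ open-chain bis-epoxide with a terminal C8–C9 oxirane and a secondary C10 pinacol boronate. The 1,2-metallate shift makes C9–C10, extrudes boron from the ring and opens the oxirane (strain release).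
3. Open chain: C4/C5 by Sharpless epoxidation; C6/C7 by Evans aldol of a senecioyl imide with the epoxy aldehyde; C8 by syn-1,3 reduction of a chloromethyl ketone (then terminal oxirane); C10 by lithiation–borylation of a primary boronate.
4. Ring order: C4–C5 oxirane → C8–C9 oxirane → boracycle → ten-membered carbocycle (key step) → α-methylene γ-lactone (allylic oxidation, aerobic lactonisation).
5. Endgame: the key step gives the 8,9-syn diol (C9 epimer), so a Mitsunobu formate inversion at C9 corrects it and masks O9 during O6 senecioylation; deformylation finishes.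

Key step: step 13

Remark: pent-1-en-4-yne, both enantiomeric series of the reagents named, and the other starting materials are taken as commercial; the key step is assumed to follow the stereochemical course of its intermolecular precedent (syn diol).

**Route**

Step 1
Reactants: 1 pent-1-en-4-yne
Product: 3 (2E)-3-methylhexa-2,5-dien-1-ol, via alkenyl(dimethyl)alane 2 (not isolated)
Conditions: Me3Al, Cp2ZrCl2 (0.25 equiv), CH2Cl2, 0 °C → rt; then n-BuLi, THF, −78 °C; (CH2O)n, → rt; aq. NH4Cl
Reagents that add atoms: trimethylaluminium, C[Al](C)C; paraformaldehyde (as formaldehyde), C=O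
Why: Negishi zirconium-catalysed carboalumination adds methyl and aluminium syn across the terminal alkyne (methyl to the internal carbon) far faster than across the isolated alkene, and hydroxymethylation of the derived alanate proceeds with retention, so the trisubstituted alkene should be formed as the E isomer.

Step 2
Reactants: 3 (2E)-3-methylhexa-2,5-dien-1-ol
Product: 4 [(2R,3R)-3-methyl-3-(prop-2-en-1-yl)oxiran-2-yl]methanol
Conditions: Ti(OiPr)4 (10 mol%), D-(−)-diethyl tartrate (12 mol%), t-BuOOH, 4 Å MS, CH2Cl2, −20 °C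
Reagents that add atoms: tert-butyl hydroperoxide, CC(C)(C)OO
Why: Sharpless asymmetric epoxidation of a geraniol-type primary allylic alcohol, in which the D-tartrate ligand delivers oxygen to the face that gives the (2R,3R)-oxirane (C4 and C5 of the target) while the isolated terminal alkene is inert to the titanium peroxide.

Step 3
Reactants: 4 [(2R,3R)-3-methyl-3-(prop-2-en-1-yl)oxiran-2-yl]methanol
Product: 5 (2S,3R)-3-methyl-3-(prop-2-en-1-yl)oxirane-2-carbaldehyde
Conditions: Dess–Martin periodinane, NaHCO3, CH2Cl2, 0 °C → rt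
Reagents that add atoms: none
Why: Dess–Martin oxidation under buffered conditions should give the sensitive epoxy aldehyde without epimerisation at C5 or opening of the oxirane, and the crude aldehyde is used directly.

Step 4
Reactants: 6 (4R)-4-benzyl-1,3-oxazolidin-2-one; 7 3-methylbut-2-enoyl chloride
Product: 9 (4R)-4-benzyl-3-(3-methylbut-2-enoyl)-1,3-oxazolidin-2-one, via lithium oxazolidinide 8 (not isolated)
Conditions: n-BuLi, THF, −78 °C; then 7, −78 → 0 °C
Reagents that add atoms: none
Why: N-acylation of the lithiated oxazolidinone by the acid chloride at low temperature is the standard entry to Evans imides and creates no stereocentre.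

Step 5
Reactants: 9 (4R)-4-benzyl-3-(3-methylbut-2-enoyl)-1,3-oxazolidin-2-one; 5 (2S,3R)-3-methyl-3-(prop-2-en-1-yl)oxirane-2-carbaldehyde
Product: 11 (4R)-4-benzyl-3-[(2R,3R)-3-hydroxy-3-[(2R,3R)-3-methyl-3-(prop-2-en-1-yl)oxiran-2-yl]-2-(prop-1-en-2-yl)propanoyl]-1,3-oxazolidin-2-one, via boron dienolate 10 (not isolated)
Conditions: Bu2BOTf, Et3N, CH2Cl2, −78 → 0 °C; then 5, −78 → 0 °C; pH 7 buffer, MeOH, H2O2, 0 °C
Reagents that add atoms: none
Why: Evans boron aldol reaction: soft enolisation removes a γ-hydrogen to give the Z boron dienolate, which reacts at its α-carbon through a Zimmerman–Traxler chair so that the (R)-benzyl auxiliary sets C7 and the 6,7-syn carbinol C6, the sense also preferred by the α-oxygenated aldehyde, which secures the 5,6-anti (erythro) epoxy alcohol.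

Step 6
Reactants: 11 Evans aldol adduct
Product: 12 (2R,3R)-3-hydroxy-N-methoxy-N-methyl-3-[(2R,3R)-3-methyl-3-(prop-2-en-1-yl)oxiran-2-yl]-2-(prop-1-en-2-yl)propanamide
Conditions: MeNH(OMe)·HCl, AlMe3, CH2Cl2, 0 °C; then 11, −20 → 0 °C; aq. potassium sodium tartrate
Reagents that add atoms: N,O-dimethylhydroxylamine hydrochloride, CNOC.Cl
Why: Weinreb transamidation in which the aluminium alkoxide of the free β-hydroxyl delivers the amide to the exocyclic carbonyl, the preformed aluminium amide being used cold so that no free AlMe3 is left to open the oxirane, and the auxiliary is released for recovery.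

Step 7
Reactants: 12 Weinreb amide
Product: 13 (3R,4R)-1-chloro-4-hydroxy-4-[(2R,3R)-3-methyl-3-(prop-2-en-1-yl)oxiran-2-yl]-3-(prop-1-en-2-yl)butan-2-one
Conditions: ICH2Cl, MeLi·LiBr, THF, −78 °C; aq. NH4Cl
Reagents that add atoms: chloroiodomethane, ClCI
Why: (Chloromethyl)lithium generated by iodine–lithium exchange in the presence of the substrate adds once to the Weinreb amide, whose chelated tetrahedral intermediate survives until the quench, to give the chloromethyl ketone after the first equivalent of base has deprotonated the hydroxyl.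

Step 8
Reactants: 13 chloromethyl ketone
Product: 15 (1R,2R)-3-methyl-1-[(2R,3R)-3-methyl-3-(prop-2-en-1-yl)oxiran-2-yl]-2-[(2S)-oxiran-2-yl]but-3-en-1-ol, via chlorohydrin 14 (not isolated)
Conditions: Et2BOMe, THF/MeOH (4:1), −78 °C; NaBH4; then aq. NaOH, H2O2, 0 °C → rt
Reagents that add atoms: none
Why: Narasaka–Prasad reduction: external hydride attacks the six-membered boron chelate of the β-hydroxy ketone axially to give the 6,8-syn diol and so sets C8, and the basic peroxide work-up frees the diol and closes the chlorohydrin by intramolecular Williamson displacement to the terminal oxirane without touching the C8–O bond.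

Step 9
Reactants: 15 bis-epoxy alcohol
Product: 16 triethyl{[(1R,2S)-3-methyl-1-[(2R,3R)-3-methyl-3-(prop-2-en-1-yl)oxiran-2-yl]-2-[(2S)-oxiran-2-yl]but-3-en-1-yl]oxy}silane
Conditions: Et3SiCl, imidazole, DMAP (cat.), CH2Cl2, 0 °C → rt
Reagents that add atoms: chlorotriethylsilane, CC[Si](Cl)(CC)CC
Why: Silylation of the only hydroxyl with a silyl chloride and imidazole avoids silyl triflates, which could trigger rearrangement of the neighbouring oxiranes.

Step 10
Reactants: 16 triethylsilyl ether
Product: 17 primary pinacol boronate (16 with CH2CH2–Bpin in place of the vinyl group)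
Conditions: [Ir(cod)Cl]2 (1.5 mol%), dppm (3 mol%), HBpin, CH2Cl2, rt
Reagents that add atoms: pinacolborane, CC1(C)OBOC1(C)C
Why: Iridium-catalysed hydroboration with pinacolborane is anti-Markovnikov and strongly prefers the monosubstituted alkene over the hindered 1,1-disubstituted isopropenyl group, while oxiranes and the silyl ether are inert.

Step 11
Reactants: 18 2,4,6-tri(propan-2-yl)benzoic acid; 19 ethanol
Product: 20 ethyl 2,4,6-tri(propan-2-yl)benzoate
Conditions: PPh3, DIAD, THF, 0 °C → rt
Reagents that add atoms: none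
Why: Mitsunobu esterification is the usual way to make hindered 2,4,6-triisopropylbenzoates of primary alcohols, the acid being too hindered for direct esterification.

Step 12
Reactants: 17 primary pinacol boronate; 20 ethyl 2,4,6-tri(propan-2-yl)benzoate
Product: 23 secondary pinacol boronate (17 homologated by CH–CH3; boron-bearing carbon C10 is R), via lithiated benzoate 21 (not isolated), via boronate complex 22 (not isolated)
Conditions: 20, (−)-sparteine, s-BuLi, Et2O, −78 °C, 5 h; then 17, −78 °C, 1 h; then reflux
Reagents that add atoms: none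
Why: Lithiation–borylation (Hoppe-type sparteine-mediated deprotonation followed by a Matteson-type 1,2-metallate rearrangement): the (S)-configured lithiated benzoate adds to boron with retention and the primary alkyl group then migrates with inversion as the benzoate leaves, so C10 is set as the (R)-boronate by reagent control.

Step 13
Reactants: 23 secondary pinacol boronate
Product: 27 (4R,5R,6R,7S,8S,9S,10R)-4,5-epoxy-6-(triethylsilyloxy)germacr-11(13)-ene-8,9-diol, via lithiated oxirane 24 (not isolated), via cyclic boronate complex 25 (not isolated), via ring-contracted boronate 26 (not isolated)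
Conditions: 23 added slowly to LiTMP (from 2,2,6,6-tetramethylpiperidine and n-BuLi, 4 equiv), THF, −30 °C, final 0.004 M; → 0 °C; then aq. NaOH, H2O2, 0 °C
Reagents that add atoms: hydrogen peroxide, OO
Why: Proposed new method: LiTMP removes the oxirane hydrogen of C9 that is trans to the C7 substituent, the lithiated oxirane 24 is trapped by the remote secondary boronate to give the eleven-membered cyclic boronate complex 25, and the C10–B bond then migrates to C9 antiperiplanar to the breaking C9–O bond, so that boron is extruded from the ring, oxirane strain is released and the ten-membered carbocycle 26 results; alkaline peroxide finally replaces boron at C9 by hydroxyl. The closest known reactions are the intermolecular homologation of boronic esters with LiTMP-lithiated terminal epoxides to syn-1,2-diols and the ring contraction of cyclic boronate complexes by 1,2-metallate rearrangement; the intramolecular medium-ring version is new. Ring closures: the boracycle forms by an eleven-membered ring closure at boron (the carbanion adds to trigonal boron) and the carbocycle by a three-centre 1,2-shift that contracts this ring from eleven to ten members while the C9–C10 bond is made. Stereocontrol: C10 migrates with retention (its configuration comes from step 12) and C9 follows from trans-lithiation relative to C8, retentive borylation, invertive migration and retentive oxidation, which gives the 8,9-syn diol, that is the C9 epimer of the target, corrected in step 16; C8 keeps its oxygen and configuration. The step needs site-selective deprotonation at the terminal oxirane CH2 (not at C7–H, at the hindered trisubstituted oxirane or next to boron), secured by the bulk of LiTMP and the accessibility of that position, intramolecular capture instead of carbenoid dimerisation or attack by LiTMP, secured by slow addition that keeps the substrate dilute, and carbon instead of oxygen migration, secured by the antiperiplanar C10–B bond of the ate complex.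

Step 14
Reactants: 27 macrocyclic 8,9-diol
Product: 28 (4R,5R,6R,7S,8S,9S,10R)-4,5-epoxy-6-(triethylsilyloxy)germacr-11(13)-ene-8,9,12-triol
Conditions: SeO2 (0.3 equiv), t-BuOOH, CH2Cl2, 0 °C → rt
Reagents that add atoms: selenium dioxide, O=[Se]=O; tert-butyl hydroperoxide, CC(C)(C)OO
Why: Selenium dioxide allylic oxidation (ene reaction then [2,3]-sigmatropic shift) of the only alkene should take place at the methyl group and not at the hindered C7 methine, giving the 2-substituted allylic alcohol, and any over-oxidised enal converges in the next step.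

Step 15
Reactants: 28 triol
Product: 29 (4R,5R,6R,7S,8S,9S,10R)-4,5-epoxy-9-hydroxy-6-(triethylsilyloxy)germacr-11(13)-en-12,8-olide
Conditions: [Cu(MeCN)4]OTf (5 mol%), 2,2'-bipyridine (5 mol%), TEMPO (5 mol%), N-methylimidazole (10 mol%), air, MeCN, rt
Reagents that add atoms: none
Why: Copper/nitroxyl aerobic oxidative lactonisation: the primary allylic alcohol is oxidised selectively to the enal, which is trapped by the adjacent C8 hydroxyl as the fused five-membered lactol and oxidised on to the α-methylene γ-lactone, under conditions that neither oxidise the secondary C9 hydroxyl nor cleave the diol.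

Step 16
Reactants: 29 9-epi hydroxy lactone
Product: 30 (4R,5R,6R,7S,8S,9R,10R)-4,5-epoxy-9-(formyloxy)-6-(triethylsilyloxy)germacr-11(13)-en-12,8-olide
Conditions: PPh3, DIAD, HCO2H, toluene, 0 °C → rt
Reagents that add atoms: formic acid, O=CO
Why: Mitsunobu reaction: SN2 displacement of the C9 oxyphosphonium ion by formate inverts C9 to the configuration of the target and leaves O9 masked as a formate for the next two steps.

Step 17
Reactants: 30 formate silyl ether
Product: 31 (4R,5R,6R,7R,8S,9R,10R)-4,5-epoxy-9-(formyloxy)-6-hydroxygermacr-11(13)-en-12,8-olide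
Conditions: HF·pyridine, pyridine, THF, 0 °C
Reagents that add atoms: none
Why: Buffered HF·pyridine cleaves the triethylsilyl ether by fluoride attack at silicon under conditions that should leave the formate, the oxirane and the α-methylene lactone untouched.

Step 18
Reactants: 31 C6 alcohol; 7 3-methylbut-2-enoyl chloride
Product: 32 (4R,5R,6R,7S,8S,9R,10R)-4,5-epoxy-9-(formyloxy)-6-(3-methylbut-2-enoyloxy)germacr-11(13)-en-12,8-olide
Conditions: pyridine, DMAP, CH2Cl2, 0 °C → rt
Reagents that add atoms: none
Why: DMAP-catalysed acylation of the only free hydroxyl (O6) with the acid chloride, pyridine being a base weak enough to limit deconjugation of the senecioyl group through its vinylketene.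

Step 19
Reactants: 32 senecioate formate
Product: 33 CNP0119422.1, (4R,5R,6R,7S,8S,9R,10R)-4,5-epoxy-9-hydroxy-6-(3-methylbut-2-enoyloxy)germacr-11(13)-en-12,8-olide
Conditions: KHCO3, MeOH/H2O, 0 °C
Reagents that add atoms: none
Why: Formate esters undergo solvolysis far faster than the conjugated senecioate or the lactone, so mild hydrogen carbonate methanolysis should free O9 selectively and complete the synthesis.

**Compound list**

1 | pent-1-en-4-yne | C=CCC#C | starting material
2 | dimethyl[(1E)-2-methylpenta-1,4-dien-1-yl]alane | C=CC/C(C)=C/[Al](C)C | intermediate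
3 | (2E)-3-methylhexa-2,5-dien-1-ol | C=CC/C(C)=C/CO | intermediate
4 | [(2R,3R)-3-methyl-3-(prop-2-en-1-yl)oxiran-2-yl]methanol | C=CC[C@@]1(C)O[C@@H]1CO | intermediate
5 | (2S,3R)-3-methyl-3-(prop-2-en-1-yl)oxirane-2-carbaldehyde | C=CC[C@@]1(C)O[C@@H]1C=O | intermediate
6 | (4R)-4-benzyl-1,3-oxazolidin-2-one | O=C1N[C@H](Cc2ccccc2)CO1 | starting material
7 | 3-methylbut-2-enoyl chloride | CC(C)=CC(Cl)=O | starting material
8 | lithium (4R)-4-benzyl-2-oxo-1,3-oxazolidin-3-ide | [Li]N1[C@H](Cc2ccccc2)COC1=O | intermediate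
9 | (4R)-4-benzyl-3-(3-methylbut-2-enoyl)-1,3-oxazolidin-2-one | CC(C)=CC(=O)N1[C@H](Cc2ccccc2)COC1=O | intermediate
10 | dibutylboron (Z)-dienolate of 9 | CCCCB(CCCC)O/C(=C\C(C)=C)N1[C@H](Cc2ccccc2)COC1=O | intermediate
11 | (4R)-4-benzyl-3-[(2R,3R)-3-hydroxy-3-[(2R,3R)-3-methyl-3-(prop-2-en-1-yl)oxiran-2-yl]-2-(prop-1-en-2-yl)propanoyl]-1,3-oxazolidin-2-one | C=CC[C@@]1(C)O[C@@H]1[C@H](O)[C@@H](C(C)=C)C(=O)N1[C@H](Cc2ccccc2)COC1=O | intermediate
12 | (2R,3R)-3-hydroxy-N-methoxy-N-methyl-3-[(2R,3R)-3-methyl-3-(prop-2-en-1-yl)oxiran-2-yl]-2-(prop-1-en-2-yl)propanamide | C=CC[C@@]1(C)O[C@@H]1[C@H](O)[C@@H](C(C)=C)C(=O)N(C)OC | intermediate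
13 | (3R,4R)-1-chloro-4-hydroxy-4-[(2R,3R)-3-methyl-3-(prop-2-en-1-yl)oxiran-2-yl]-3-(prop-1-en-2-yl)butan-2-one | C=CC[C@@]1(C)O[C@@H]1[C@H](O)[C@@H](C(C)=C)C(=O)CCl | intermediate
14 | (2S,3R,4R)-1-chloro-4-[(2R,3R)-3-methyl-3-(prop-2-en-1-yl)oxiran-2-yl]-3-(prop-1-en-2-yl)butane-2,4-diol | C=CC[C@@]1(C)O[C@@H]1[C@H](O)[C@@H](C(C)=C)[C@H](O)CCl | intermediate
15 | (1R,2R)-3-methyl-1-[(2R,3R)-3-methyl-3-(prop-2-en-1-yl)oxiran-2-yl]-2-[(2S)-oxiran-2-yl]but-3-en-1-ol | C=CC[C@@]1(C)O[C@@H]1[C@H](O)[C@@H](C(C)=C)[C@H]1CO1 | intermediate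
16 | triethyl{[(1R,2S)-3-methyl-1-[(2R,3R)-3-methyl-3-(prop-2-en-1-yl)oxiran-2-yl]-2-[(2S)-oxiran-2-yl]but-3-en-1-yl]oxy}silane | C=CC[C@@]1(C)O[C@@H]1[C@H](O[Si](CC)(CC)CC)[C@@H](C(C)=C)[C@H]1CO1 | intermediate
17 | primary pinacol boronate (16 with CH2CH2–Bpin in place of the vinyl group) | CC1(C)OB(CCC[C@@]2(C)O[C@@H]2[C@H](O[Si](CC)(CC)CC)[C@@H](C(C)=C)[C@H]2CO2)OC1(C)C | intermediate
18 | 2,4,6-tri(propan-2-yl)benzoic acid | CC(C)c1cc(C(C)C)c(C(=O)O)c(C(C)C)c1 | starting material
19 | ethanol | CCO | starting material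
20 | ethyl 2,4,6-tri(propan-2-yl)benzoate | CCOC(=O)c1c(C(C)C)cc(C(C)C)cc1C(C)C | intermediate
21 | (1S)-1-lithioethyl 2,4,6-tri(propan-2-yl)benzoate (sparteine complex) | [Li][C@@H](C)OC(=O)c1c(C(C)C)cc(C(C)C)cc1C(C)C | intermediate
22 | lithium boronate complex of 17 and 21 | [Li+].CC1(C)O[B-](CCC[C@@]2(C)O[C@@H]2[C@H](O[Si](CC)(CC)CC)[C@@H](C(C)=C)[C@H]2CO2)([C@@H](C)OC(=O)c2c(C(C)C)cc(C(C)C)cc2C(C)C)OC1(C)C | intermediate
23 | secondary pinacol boronate, (R) at the boron-bearing carbon C10 | CC1(C)OB([C@H](C)CCC[C@@]2(C)O[C@@H]2[C@H](O[Si](CC)(CC)CC)[C@@H](C(C)=C)[C@H]2CO2)OC1(C)C | intermediate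
24 | C9-lithiated oxirane of 23 (lithium trans to C7) | CC1(C)OB([C@H](C)CCC[C@@]2(C)O[C@@H]2[C@H](O[Si](CC)(CC)CC)[C@@H](C(C)=C)[C@H]2[C@H]([Li])O2)OC1(C)C | intermediate
25 | eleven-membered cyclic lithium boronate complex (B bonded to C9 and C10) | [Li+].CC1(C)O[B-]2(OC1(C)C)[C@H](C)CCC[C@@]3(C)O[C@@H]3[C@H](O[Si](CC)(CC)CC)[C@@H](C(C)=C)[C@@H]4O[C@H]42 | intermediate
26 | ten-membered C9 pinacol boronate, lithium C8 alkoxide | [Li+].C[C@@H]1CCC[C@@]2(C)O[C@@H]2[C@H](O[Si](CC)(CC)CC)[C@@H](C(C)=C)[C@H]([O-])[C@H]1B3OC(C)(C)C(C)(C)O3 | intermediate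
27 | (4R,5R,6R,7S,8S,9S,10R)-4,5-epoxy-6-(triethylsilyloxy)germacr-11(13)-ene-8,9-diol | C[C@@H]1CCC[C@@]2(C)O[C@@H]2[C@H](O[Si](CC)(CC)CC)[C@@H](C(C)=C)[C@H](O)[C@H]1O | intermediate
28 | (4R,5R,6R,7S,8S,9S,10R)-4,5-epoxy-6-(triethylsilyloxy)germacr-11(13)-ene-8,9,12-triol | C[C@@H]1CCC[C@@]2(C)O[C@@H]2[C@H](O[Si](CC)(CC)CC)[C@@H](C(CO)=C)[C@H](O)[C@H]1O | intermediate
29 | (4R,5R,6R,7S,8S,9S,10R)-4,5-epoxy-9-hydroxy-6-(triethylsilyloxy)germacr-11(13)-en-12,8-olide | C[C@@H]1CCC[C@@]2(C)O[C@@H]2[C@H](O[Si](CC)(CC)CC)[C@H]3C(=C)C(=O)O[C@@H]3[C@H]1O | intermediate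
30 | (4R,5R,6R,7S,8S,9R,10R)-4,5-epoxy-9-(formyloxy)-6-(triethylsilyloxy)germacr-11(13)-en-12,8-olide | C[C@@H]1CCC[C@@]2(C)O[C@@H]2[C@H](O[Si](CC)(CC)CC)[C@H]3C(=C)C(=O)O[C@@H]3[C@@H]1OC=O | intermediate
31 | (4R,5R,6R,7R,8S,9R,10R)-4,5-epoxy-9-(formyloxy)-6-hydroxygermacr-11(13)-en-12,8-olide | C[C@@H]1CCC[C@@]2(C)O[C@@H]2[C@H](O)[C@H]3C(=C)C(=O)O[C@@H]3[C@@H]1OC=O | intermediate
32 | (4R,5R,6R,7S,8S,9R,10R)-4,5-epoxy-9-(formyloxy)-6-(3-methylbut-2-enoyloxy)germacr-11(13)-en-12,8-olide | C[C@@H]1CCC[C@@]2(C)O[C@@H]2[C@H](OC(=O)C=C(C)C)[C@H]3C(=C)C(=O)O[C@@H]3[C@@H]1OC=O | intermediate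
33 | CNP0119422.1, (4R,5R,6R,7S,8S,9R,10R)-4,5-epoxy-9-hydroxy-6-(3-methylbut-2-enoyloxy)germacr-11(13)-en-12,8-olide | C=C1C(=O)O[C@@H]2[C@H](O)[C@H](C)CCC[C@@]3(C)O[C@@H]3[C@H](OC(=O)C=C(C)C)[C@@H]12 | target

**Step count and risks**

Total step count: 19. Longest linear sequence: 17 steps (1–3, 5–10, 12–19).

Steps most likely to fail:

Step 13 (key step). The lithiated oxirane may be consumed by carbenoid pathways (1,2-hydride shift, dimerisation, attack by LiTMP) before the entropically slow closure of the eleven-membered boronate complex, or the β-oxido boronate may eliminate boron and oxygen before it is oxidised. The fallback uses known chemistry and sets out from 16. The same lithiated-epoxide homologation is run intermolecularly (LiTMP, THF, −30 °C) in the presence of (R)-but-3-en-2-ylboronic acid pinacol ester F1, followed by NaOH/H2O2, to give the open-chain 8,9-syn diol diene F2. Ring-closing metathesis of F2 (second-generation Grubbs catalyst, dilute CH2Cl2, reflux) should close the ten-membered ring at C1=C2 to give cyclodecene diol F3. Diimide (2-nitrobenzenesulfonyl hydrazide, Et3N) is expected to saturate the strained endocyclic alkene in preference to the hindered isopropenyl group, and the route is rejoined at 27.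

Step 16. Elimination of the activated C9 oxygen toward C10 or C8, or failure of SN2 attack at the hindered ring carbinol, may compete with inversion. The fallback sets out from 29: triflation (Tf2O, pyridine, CH2Cl2, −20 °C) gives the C9 triflate F4; Lattrell–Dax displacement with tetrabutylammonium nitrite (toluene/DMF, rt; the nitrite ester hydrolyses on work-up) gives the C9-inverted alcohol F5; formylation (acetic formic anhydride, pyridine, 0 °C) rejoins the route at 30.

Step 14. Acid-promoted transannular opening of the C4–C5 oxirane by the free C8 hydroxyl, over-oxidation, or oxidation at the C7 methine may erode the allylic oxidation. The fallback sets out from 27: a Schenck ene reaction with singlet oxygen (O2, hν, tetraphenylporphyrin, CH2Cl2, 0 °C) under neutral conditions gives the allylic hydroperoxide F6, and reduction with PPh3 rejoins the route at 28.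

**Further compounds**

F1 | step 13 | (R)-2-(but-3-en-2-yl)-4,4,5,5-tetramethyl-1,3,2-dioxaborolane | C=C[C@@H](C)B1OC(C)(C)C(C)(C)O1
F2 | step 13 | open-chain 8,9-syn diol diene (C10 vinyl, C3 allyl) | C=CC[C@@]1(C)O[C@@H]1[C@H](O[Si](CC)(CC)CC)[C@@H](C(C)=C)[C@H](O)[C@@H](O)[C@H](C)C=C
F3 | step 13 | 1,2-didehydro derivative of 27 (cyclodecene diol) | C[C@@H]1C=CC[C@@]2(C)O[C@@H]2[C@H](O[Si](CC)(CC)CC)[C@@H](C(C)=C)[C@H](O)[C@H]1O
F4 | step 16 | C9 trifluoromethanesulfonate of 29 | C[C@@H]1CCC[C@@]2(C)O[C@@H]2[C@H](O[Si](CC)(CC)CC)[C@H]3C(=C)C(=O)O[C@@H]3[C@H]1OS(=O)(=O)C(F)(F)F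
F5 | step 16 | (9R)-epimer of 29 (C9-inverted alcohol) | C[C@@H]1CCC[C@@]2(C)O[C@@H]2[C@H](O[Si](CC)(CC)CC)[C@H]3C(=C)C(=O)O[C@@H]3[C@@H]1O
F6 | step 14 | C12 allylic hydroperoxide of 27 | C[C@@H]1CCC[C@@]2(C)O[C@@H]2[C@H](O[Si](CC)(CC)CC)[C@@H](C(COO)=C)[C@H](O)[C@H]1O
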